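**Retrosynthetic overview**

1. The C5 side chain is attached last by B-alkyl Suzuki coupling of a 5-bromo-4-hydroxybenzofuran-3-carbaldehyde with hydroborated 2-methylbut-3-en-2-ol, under base, so the tertiary alcohol never meets acid. The 4-OH comes from chelation-controlled cleavage of the 4-OMe beside the 3-CHO.
2. The furan ring is the only ring built (rings A and B are bought benzene rings). It is closed through the O1–C2 bond by a platinum-catalysed cyclisation of an o-alkynylaryl diethyl orthoformate, in which the diethoxymethyl group moves from O to C3 and is then hydrolysed to the 3-CHO.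
3. The diarylalkyne comes from Sonogashira coupling of 4-bromo-2-iodo-3,5-dimethoxyphenol (ring A) with 4-ethynyl-3-methoxyphenol (ring B).
4. The ring A piece comes from 2-bromo-1,3-dimethoxybenzene by C–H borylation/oxidation and ortho-iodination, both regiochemically unambiguous because of the mirror symmetry. The ring B piece comes from 4-hydroxy-2-methoxybenzaldehyde by one-carbon homologation.

Assumption: the target has no stereocentre (it is achiral), so there is no enantiomer to select and no stereocontrol is needed.

**Route**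

Step 1
Reactants: 1 2-bromo-1,3-dimethoxybenzene
Product: 3 4-bromo-3,5-dimethoxyphenol, via arylboronic ester 2 (not isolated)
Conditions: [Ir(OMe)(cod)]2 (1.5 mol %), 4,4'-di-tert-butyl-2,2'-bipyridine (3 mol %), B2pin2 (1.0 equiv), THF, 80 °C; then 30% H2O2, 3 M NaOH, THF, 0 °C → rt
Reagents that add atoms: hydrogen peroxide (OO)
Why: Iridium-catalysed C–H borylation is sterically controlled and takes only the C–H that has no ortho substituent (meta to both OMe, para to Br) without touching C–Br, and basic peroxide then turns C–B into C–O (borylation/ipso-hydroxylation), giving a phenol whose two ortho positions are equivalent.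

Step 2
Reactants: 3 4-bromo-3,5-dimethoxyphenol
Product: 4 4-bromo-2-iodo-3,5-dimethoxyphenol
Conditions: NIS (1.0 equiv, slow addition), MeCN, −10 → 0 °C, dark
Reagents that add atoms: N-iodosuccinimide (O=C1CCC(=O)N1I)
Why: Electrophilic aromatic iodination of a phenol whose para position is blocked by Br and whose two ortho positions are symmetry-equivalent, so mono-iodination can give only the isomer with iodine between OH and OMe.

Step 3
Reactants: 5 4-hydroxy-2-methoxybenzaldehyde
Product: 6 4-ethynyl-3-methoxyphenol
Conditions: dimethyl (1-diazo-2-oxopropyl)phosphonate (1.5 equiv), K2CO3 (3 equiv), MeOH, rt, 24 h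
Reagents that add atoms: dimethyl (1-diazo-2-oxopropyl)phosphonate (CC(=O)C(=[N+]=[N-])P(=O)(OC)OC)
Why: Seyferth–Gilbert homologation in its Ohira–Bestmann form converts ArCHO directly into ArC≡CH under K2CO3/MeOH, and the free phenol (present as phenoxide) only slows the addition.

Step 4
Reactants: 4 4-bromo-2-iodo-3,5-dimethoxyphenol; 6 4-ethynyl-3-methoxyphenol (1.2 equiv)
Product: 7 4-bromo-2-[(4-hydroxy-2-methoxyphenyl)ethynyl]-3,5-dimethoxyphenol
Conditions: Pd(PPh3)2Cl2 (3 mol %), CuI (5 mol %), Et3N (3 equiv), THF, rt, degassed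
Reagents that add atoms: none
Why: Sonogashira coupling in which zerovalent palladium inserts into C–I far faster than into the hindered, electron-rich C–Br, and at room temperature the free o-alkynylphenol does not yet cyclise.

Step 5
Reactants: 7 4-bromo-2-[(4-hydroxy-2-methoxyphenyl)ethynyl]-3,5-dimethoxyphenol
Product: 10 5-bromo-2-(4-hydroxy-2-methoxyphenyl)-4,6-dimethoxy-1-benzofuran-3-carbaldehyde, via bis(diethoxymethyl) ether 8 (not isolated), via diethyl acetal 9 (not isolated)
Conditions: HC(OEt)3 (neat, large excess), 125 °C, EtOH distilled off, then evaporate; PtCl2 (5 mol %), 1,5-cyclooctadiene (20 mol %), toluene, 40 °C; then 1 M HCl, THF, rt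
Reagents that add atoms: triethyl orthoformate (CCOC(OCC)OCC); water (O)
Why: Proposed new method: platinum-dichloride-catalysed oxy-cyclisation with O-to-C3 shift of a diethoxymethyl group — divalent platinum π-activates the alkyne, the aryl oxygen of the orthoformate adds anti (5-endo-dig) to form the O1–C2 bond and a 3-platinated oxonium ion, the O–CH(OEt)2 bond ionises to the strongly stabilised diethoxycarbenium ion, and this is captured inside the ion pair by the nucleophilic C3–Pt carbon, releasing PtCl2 and the 3-(diethoxymethyl)benzofuran, after which dilute acid hydrolyses the acetal to CHO and the bystander ring B orthoformate back to OH; the closest known reaction type is the platinum-catalysed carboalkoxylation of o-alkynylphenyl acetals (1,3-migration of an α-alkoxyalkyl group), which has not been shown for an orthoformate-derived, formyl-level migrating group, and the two methoxy groups ortho to the alkyne cannot migrate, so only the orthoformate oxygen closes the ring.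

Step 6
Reactants: 10 5-bromo-2-(4-hydroxy-2-methoxyphenyl)-4,6-dimethoxy-1-benzofuran-3-carbaldehyde
Product: 11 5-bromo-4-hydroxy-2-(4-hydroxy-2-methoxyphenyl)-6-methoxy-1-benzofuran-3-carbaldehyde
Conditions: BCl3 (3 equiv), CH2Cl2, −78 → 0 °C; then H2O, 0 °C
Reagents that add atoms: none
Why: Chelation-controlled Lewis-acid ether cleavage, in which BCl3 bridges the formyl oxygen and the neighbouring C4 methoxy oxygen (O···O about 2.5 Å) and this methoxy group is also twisted out of plane between C3a and C5–Br, so chloride removes only its methyl group while the C6 and ring B methoxy groups stay.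

Step 7
Reactants: 11 5-bromo-4-hydroxy-2-(4-hydroxy-2-methoxyphenyl)-6-methoxy-1-benzofuran-3-carbaldehyde; 12 2-methylbut-3-en-2-ol (2 equiv)
Product: 14 4-hydroxy-5-(3-hydroxy-3-methylbutyl)-2-(4-hydroxy-2-methoxyphenyl)-6-methoxy-1-benzofuran-3-carbaldehyde, via borane adduct 13 (not isolated)
Conditions: 12, 9-BBN (2.2 equiv per 12), THF, 0 → 60 °C; then 11, Pd(OAc)2 (5 mol %), SPhos (10 mol %), 3 M aq. K3PO4 (5 equiv), THF, 65 °C; aq. NH4Cl work-up
Reagents that add atoms: none
Why: B-alkyl Suzuki–Miyaura coupling, in which anti-Markovnikov hydroboration of the terminal alkene with 9-BBN gives the primary alkylborane that transfers the 3-hydroxy-3-methylbutyl chain to C5 under basic conditions (the tertiary alcohol and the ortho phenol therefore cannot close to a chroman), with SPhos-ligated palladium chosen for the hindered, electron-rich bromide.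

**Compound list**

1 | 2-bromo-1,3-dimethoxybenzene | COc1cccc(OC)c1Br | starting material
2 | 2-(4-bromo-3,5-dimethoxyphenyl)-4,4,5,5-tetramethyl-1,3,2-dioxaborolane | COc1cc(cc(OC)c1Br)B1OC(C)(C)C(C)(C)O1 | intermediate (not isolated)
3 | 4-bromo-3,5-dimethoxyphenol | COc1cc(O)cc(OC)c1Br | intermediate
4 | 4-bromo-2-iodo-3,5-dimethoxyphenol | COc1cc(O)c(I)c(OC)c1Br | intermediate
5 | 4-hydroxy-2-methoxybenzaldehyde | COc1cc(O)ccc1C=O | starting material
6 | 4-ethynyl-3-methoxyphenol | COc1cc(O)ccc1C#C | intermediate
7 | 4-bromo-2-[(4-hydroxy-2-methoxyphenyl)ethynyl]-3,5-dimethoxyphenol | COc1cc(O)ccc1C#Cc1c(O)cc(OC)c(Br)c1OC | intermediate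
8 | 2-bromo-5-(diethoxymethoxy)-4-{[4-(diethoxymethoxy)-2-methoxyphenyl]ethynyl}-1,3-dimethoxybenzene | CCOC(OCC)Oc1ccc(C#Cc2c(OC(OCC)OCC)cc(OC)c(Br)c2OC)c(OC)c1 | intermediate (not isolated)
9 | 5-bromo-3-(diethoxymethyl)-2-[4-(diethoxymethoxy)-2-methoxyphenyl]-4,6-dimethoxy-1-benzofuran | CCOC(OCC)Oc1ccc(-c2oc3cc(OC)c(Br)c(OC)c3c2C(OCC)OCC)c(OC)c1 | intermediate (not isolated)
10 | 5-bromo-2-(4-hydroxy-2-methoxyphenyl)-4,6-dimethoxy-1-benzofuran-3-carbaldehyde | COc1cc(O)ccc1-c1oc2cc(OC)c(Br)c(OC)c2c1C=O | intermediate
11 | 5-bromo-4-hydroxy-2-(4-hydroxy-2-methoxyphenyl)-6-methoxy-1-benzofuran-3-carbaldehyde | COc1cc(O)ccc1-c1oc2cc(OC)c(Br)c(O)c2c1C=O | intermediate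
12 | 2-methylbut-3-en-2-ol | CC(C)(O)C=C | starting material
13 | 9-{3-[(9-borabicyclo[3.3.1]nonan-9-yl)oxy]-3-methylbutyl}-9-borabicyclo[3.3.1]nonane | CC(C)(CCB1C2CCCC1CCC2)OB1C2CCCC1CCC2 | intermediate (not isolated)
14 | 4-hydroxy-5-(3-hydroxy-3-methylbutyl)-2-(4-hydroxy-2-methoxyphenyl)-6-methoxy-1-benzofuran-3-carbaldehyde | COc1cc(O)ccc1-c1oc2cc(OC)c(CCC(C)(C)O)c(O)c2c1C=O | target

**Step count and risks**

Total step count: 7. Longest linear sequence: 6 steps (steps 1, 2, 4, 5, 6, 7); step 3 is a one-step side branch.

Steps most likely to fail: 5, 6 and 7.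

Step 5 (the new platinum step). Incomplete O-orthoformylation would leave free phenol that simply cycloisomerises to the 3-H benzofuran. A carbenium ion that escapes the ion pair could formylate C7 or be lost to proto-deplatination. The fallback uses known chemistry, sets out from 7 and comes back at 10. Iodocyclisation of 7 (I2 1.1 equiv, NaHCO3, CH2Cl2, 0 °C) is an electrophilic 5-endo-dig closure through the free phenol oxygen, so it is still an O1–C2 ring closure. It gives 5-bromo-2-(4-hydroxy-2-methoxyphenyl)-3-iodo-4,6-dimethoxy-1-benzofuran F1. Iodine–magnesium exchange (i-PrMgCl·LiCl 2.3 equiv, THF, −20 °C) follows; the first equivalent deprotonates the phenol and C–Br is not exchanged at this temperature. This gives chloromagnesium 4-[5-bromo-3-(chloromagnesio)-4,6-dimethoxy-1-benzofuran-2-yl]-3-methoxyphenoxide F2, which is quenched with DMF and worked up with aqueous NH4Cl to give 10.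

Step 6 (selective demethylation). The chelate between 3-CHO and 4-OMe is seven-membered, so complete selectivity over the C6 and ring B methoxy groups is not certain. The fallback reverses the order of the endgame; it sets out from 10 and comes back at 14. B-alkyl Suzuki coupling of 10 with borane adduct 13 (Pd(OAc)2, SPhos, aq. K3PO4, THF, 65 °C) is done while C5–Br is flanked only by two methoxy groups. It gives 5-(3-hydroxy-3-methylbutyl)-2-(4-hydroxy-2-methoxyphenyl)-4,6-dimethoxy-1-benzofuran-3-carbaldehyde F3. The 4-OMe is then cleaved with MgI2·OEt2 (4 equiv, toluene, 80 °C; aq. NH4Cl work-up). This aprotic magnesium chelate with iodide as the nucleophile keeps the tertiary alcohol as its magnesium alkoxide, so no carbocation and no chroman can form, and 14 results.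

Step 7 (late B-alkyl Suzuki coupling). The bromide is flanked by a phenoxide and a methoxy group, transmetalation of the alkylborane may be slow, and the borane could reduce the aldehyde. The fallback replaces the sp3 coupling by Heck coupling plus alkene reduction; it sets out from 11 and comes back at 14. Heck reaction of 11 with 12 (Pd(OAc)2 5 mol %, P(o-tol)3 10 mol %, excess Et3N, DMF, 100 °C) gives 4-hydroxy-5-[(E)-3-hydroxy-3-methylbut-1-en-1-yl]-2-(4-hydroxy-2-methoxyphenyl)-6-methoxy-1-benzofuran-3-carbaldehyde F4. Hydrogenation of the C=C bond with RhCl(PPh3)3 (5 mol %) and H2 (3 bar) in benzene/EtOH at rt leaves the aldehyde and the allylic C–O bond alone and gives 14. The medium is kept basic or neutral throughout so that the o-hydroxy allylic alcohol does not close to a chromene.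

**Further compounds**

F1 | step 5 | 5-bromo-2-(4-hydroxy-2-methoxyphenyl)-3-iodo-4,6-dimethoxy-1-benzofuran | COc1cc(O)ccc1-c1oc2cc(OC)c(Br)c(OC)c2c1I
F2 | step 5 | chloromagnesium 4-[5-bromo-3-(chloromagnesio)-4,6-dimethoxy-1-benzofuran-2-yl]-3-methoxyphenoxide | COc1cc(O[Mg]Cl)ccc1-c1oc2cc(OC)c(Br)c(OC)c2c1[Mg]Cl
F3 | step 6 | 5-(3-hydroxy-3-methylbutyl)-2-(4-hydroxy-2-methoxyphenyl)-4,6-dimethoxy-1-benzofuran-3-carbaldehyde | COc1cc(O)ccc1-c1oc2cc(OC)c(CCC(C)(C)O)c(OC)c2c1C=O
F4 | step 7 | 4-hydroxy-5-[(E)-3-hydroxy-3-methylbut-1-en-1-yl]-2-(4-hydroxy-2-methoxyphenyl)-6-methoxy-1-benzofuran-3-carbaldehyde | COc1cc(O)ccc1-c1oc2cc(OC)c(/C=C/C(C)(C)O)c(O)c2c1C=O
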